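**Plan** (shikimate numbering: C1 carries CO2Me, C2 is the vinylic CH, C3/C4/C5 carry the acetate, propanoate and (R)-2-methylbutanoate, C6 is CH2)

- Retrosynthesis: the O4 propanoate comes off first. The O5 ester and O4 go back to a C4–C5 epoxide cis to O3, and the O3 acetate to an allylic alcohol. The ring is then cut at C2–C3 and C6–C1.
- Enabling feature: in the cyclohexene ring, C3(O)–C4=C5–C6H2 is a latent 1-oxygenated buta-1,3-diene and C1(CO2Me)=C2H a latent propiolate. O3 and the ester are 1,3 to each other, opposite to the native Diels–Alder sense, so a nitro group on C2 serves as a temporary director and then leaves as HNO2 to create C1=C2.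
- Forward: methyl acrylate is converted into methyl (E)-3-nitroacrylate, and a [4+2] addition with 1-silyloxybutadiene closes the only ring. Loss of HNO2 and desilylation give the dienol, which is carried on by directed epoxidation, acetylation, epoxide opening at C5 and propanoylation.
- Stereochemistry: C3 arises racemic in the cycloaddition and is fixed by a lipase resolution that also installs the acetate. C4 comes from hydroxyl-directed syn epoxidation and C5 from SN2 inversion in the epoxide opening. The side-chain centre comes from (R)-2-methylbutanoic acid; the target SMILES encodes the R acid.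

Key step: step 3

Remark: compounds 1, 4 and 10 are taken as commercial; dienophile 3 is made in two steps because it is not reliably stocked.

Step 1
Reactants: 1 methyl acrylate
Product: 2 methyl 2-iodo-3-nitropropanoate (racemic)
Conditions: N2O4, I2, Et2O, 0 °C to rt
Reagents that add atoms: dinitrogen tetroxide, O=[N+]([O-])[N+](=O)[O-]; iodine, II
Why: Radical nitro-iodination of an acrylate, in which NO2 adds to the unsubstituted β-carbon and the α-ester radical is capped by iodine, a known preparation of this compound.

Step 2
Reactants: 2 methyl 2-iodo-3-nitropropanoate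
Product: 3 methyl (E)-3-nitroprop-2-enoate
Conditions: NaOAc, Et2O, 0 °C to rt
Reagents that add atoms: none
Why: Acetate removes the acidic proton α to the nitro group and iodide leaves (dehydrohalogenation), which should give the conjugated E nitroalkene as the favoured isomer.

Step 3
Reactants: 3 methyl (E)-3-nitroprop-2-enoate; 4 (E)-1-(trimethylsilyloxy)buta-1,3-diene
Product: 7 methyl 3-hydroxycyclohexa-1,4-diene-1-carboxylate (racemic), via nitro cycloadduct 5 (not isolated), via trimethylsilyl ether 6 (not isolated)
Conditions: 4 (1.3 equiv), CH2Cl2, 0 °C to rt; then DBU (1.05 equiv), 0 °C; aqueous wash; then citric acid, MeOH, 0 °C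
Reagents that add atoms: none
Why: A normal-electron-demand, concerted but asynchronous Diels–Alder reaction joins the unsubstituted diene terminus (largest HOMO coefficient, future C6) to the nitroalkene carbon β to nitro (largest LUMO coefficient, future C1), so that C6–C1 and C2–C3 form together; the closest known reaction type is the use of a β-nitroacrylate as a propiolate equivalent of reversed regiochemistry with 1-oxygenated dienes. The six-membered ring, the only ring of the target, is closed by this intermolecular suprafacial [4+2] addition. The selectivity needed is regiochemical (O3 next to C2, ester 1,3 to oxygen), and it is secured because nitro outranks the ester as acceptor and the silyloxy donor polarises the diene in the matching sense. DBU then removes the only proton α to the ester (C1–H) and nitrite leaves from C2 (E1cB), which places the alkene at C1=C2 without ambiguity, while the silyl ether keeps O3 from acting as a leaving group. C3 is the one stereocentre that survives and it forms as a racemate here, its absolute configuration being fixed in step 5; the transient centres at C1 and C2 (nitro trans to ester, mainly cis to silyloxy by the endo rule) are erased by the elimination. Mild acidic methanolysis finally frees the allylic alcohol that directs the next step.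

Step 4
Reactants: 7 methyl 3-hydroxycyclohexa-1,4-diene-1-carboxylate (racemic)
Product: 8 methyl 4,5-epoxy-3-hydroxycyclohex-1-ene-1-carboxylate (racemic, epoxide cis to hydroxyl)
Conditions: VO(acac)2 (2 mol %), t-BuOOH, CH2Cl2, 0 °C
Reagents that add atoms: tert-butyl hydroperoxide, CC(C)(C)OO
Why: Hydroxyl-directed vanadium-catalysed epoxidation should deliver oxygen from the alkoxide-bound peroxide to the electron-rich C4=C5 alkene on the face of the C3 hydroxyl (setting C4 and C5 cis to O3), the ester-conjugated C1=C2 alkene being too electron-poor to react.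

Step 5
Reactants: 8 methyl 4,5-epoxy-3-hydroxycyclohex-1-ene-1-carboxylate (racemic)
Product: 9 methyl (3R,4S,5S)-3-acetoxy-4,5-epoxycyclohex-1-ene-1-carboxylate
Conditions: immobilised Candida antarctica lipase B, vinyl acetate, t-BuOMe, 30 °C, stopped near half conversion; chromatography
Reagents that add atoms: vinyl acetate, C=COC(C)=O
Why: Lipase-catalysed kinetic resolution by enantioselective transesterification should acetylate the (3R) alcohol (epoxide-bearing C4 as the large and planar vinylic C2 as the medium substituent in the empirical size model) and leave its enantiomer, which fixes the absolute configuration of C3, C4 and C5 and installs the C3 acetate of the target in the same operation.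

Step 6
Reactants: 9 methyl (3R,4S,5S)-3-acetoxy-4,5-epoxycyclohex-1-ene-1-carboxylate; 10 (R)-2-methylbutanoic acid
Product: 11 methyl (3R,4S,5R)-3-acetoxy-4-hydroxy-5-[(2R)-2-methylbutanoyloxy]cyclohex-1-ene-1-carboxylate
Conditions: 10 (1.5 equiv), Co(salen) [Co(C16H14N2O2), N,N'-bis(salicylidene)ethylenediaminocobalt] (5 mol %), air, i-Pr2NEt (1 equiv), t-BuOMe, rt
Reagents that add atoms: none
Why: Cobalt–salen-catalysed addition of a carboxylic acid to an epoxide should proceed by SN2 attack of the carboxylate anti to the epoxide oxygen at C5, the carbon remote from the electron-withdrawing acetoxy-bearing C3 (as in azide openings of 3-alkoxy-4,5-epoxycyclohex-1-enecarboxylates), which inverts C5 and leaves O4 cis to O3.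

Step 7
Reactants: 11 methyl (3R,4S,5R)-3-acetoxy-4-hydroxy-5-[(2R)-2-methylbutanoyloxy]cyclohex-1-ene-1-carboxylate
Product: 12 methyl (3R,4S,5R)-3-acetoxy-5-[(2R)-2-methylbutanoyloxy]-4-propanoyloxycyclohex-1-ene-1-carboxylate (target)
Conditions: (EtCO)2O, Sc(OTf)3 (1 mol %), MeCN, −20 °C
Reagents that add atoms: propanoic anhydride, CCC(=O)OC(=O)CC
Why: Lewis-acid-catalysed acylation of the hindered C4 hydroxyl is fast under non-basic conditions, which should avoid base-mediated migration of the neighbouring acetyl and 2-methylbutanoyl groups, and no stereocentre is touched.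

**Compound list**

1 | methyl acrylate | C=CC(=O)OC | starting material
2 | methyl 2-iodo-3-nitropropanoate (racemic) | COC(=O)C(I)C[N+](=O)[O-] | intermediate
3 | methyl (E)-3-nitroprop-2-enoate | COC(=O)/C=C/[N+](=O)[O-] | intermediate
4 | (E)-1-(trimethylsilyloxy)buta-1,3-diene | C=C/C=C/O[Si](C)(C)C | starting material
5 | methyl 2-nitro-3-(trimethylsilyloxy)cyclohex-4-ene-1-carboxylate (racemic; nitro trans to ester, cis to silyloxy; relative configuration shown) | C[Si](C)(C)O[C@@H]1[C@H]([N+](=O)[O-])[C@@H](C(=O)OC)CC=C1 | intermediate
6 | methyl 3-(trimethylsilyloxy)cyclohexa-1,4-diene-1-carboxylate (racemic) | COC(=O)C1=CC(O[Si](C)(C)C)C=CC1 | intermediate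
7 | methyl 3-hydroxycyclohexa-1,4-diene-1-carboxylate (racemic) | COC(=O)C1=CC(O)C=CC1 | intermediate
8 | methyl 4,5-epoxy-3-hydroxycyclohex-1-ene-1-carboxylate (racemic, epoxide cis to hydroxyl; relative configuration shown) | O[C@@H]1C=C(C(=O)OC)C[C@@H]2O[C@H]12 | intermediate
9 | methyl (3R,4S,5S)-3-acetoxy-4,5-epoxycyclohex-1-ene-1-carboxylate | CC(=O)O[C@@H]1C=C(C(=O)OC)C[C@@H]2O[C@H]12 | intermediate
10 | (R)-2-methylbutanoic acid | CC[C@@H](C)C(=O)O | starting material
11 | methyl (3R,4S,5R)-3-acetoxy-4-hydroxy-5-[(2R)-2-methylbutanoyloxy]cyclohex-1-ene-1-carboxylate | O[C@@H]1[C@H](OC(C)=O)C=C(C(=O)OC)C[C@H]1OC(=O)[C@H](C)CC | intermediate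
12 | methyl (3R,4S,5R)-3-acetoxy-5-[(2R)-2-methylbutanoyloxy]-4-propanoyloxycyclohex-1-ene-1-carboxylate | CCC(=O)O[C@@H]1[C@H](OC(C)=O)C=C(C(=O)OC)C[C@H]1OC(=O)[C@H](C)CC | target

Total step count: 7. Longest linear sequence: 7 steps (1 to 12).

**Steps most likely to fail**

Step 3. During the DBU stage the nitronate may expel silanolate, or the doubly allylic 1,4-diene may isomerise into conjugation or aromatise with loss of the C3 oxygen. The fallback sets out from 3 and 4 and returns at 8. The crude cycloadduct 5 is desilylated at once (citric acid, MeOH, 0 °C) to the racemic nitro alcohol methyl 3-hydroxy-2-nitrocyclohex-4-ene-1-carboxylate F1. Its hydroxyl directs VO(acac)2/t-BuOOH epoxidation of the only alkene to the syn nitro epoxy alcohol methyl 4,5-epoxy-3-hydroxy-2-nitrocyclohexane-1-carboxylate F2. DBU (THF, −20 °C) then removes nitrous acid through the ester enolate to give 8, so that no 1,4-diene is ever exposed to base.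

Step 5. The lipase may discriminate the two enantiomers too weakly, or prefer the (3S) alcohol. The fallback sets out from 8 and returns at 9 by classical resolution through diastereomeric esters. DCC/DMAP coupling of 8 with (S)-2-methoxy-2-phenylacetic acid gives the (3R,4S,5S)-epoxy alcohol (S)-2-methoxy-2-phenylacetate F3 and its (3S,4R,5R) diastereomer F4, which are separated by chromatography or crystallisation. K2CO3 in MeOH at 0 °C releases the enantiopure epoxy alcohol methyl (3R,4R,5S)-4,5-epoxy-3-hydroxycyclohex-1-ene-1-carboxylate F5 from F3, and Ac2O/pyridine converts it into 9. If the enzyme merely shows the opposite preference, the alcohol recovered from step 5 is F5 and is acetylated in the same way.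

Step 6. The hindered, weakly nucleophilic carboxylate may open the epoxide too slowly, so that acetyl migration from O3 to the new O4 hydroxyl or attack at C4 competes. The fallback sets out from 9 and returns at 11. The epoxide is opened with water instead (cat. HClO4, THF–H2O, 0 °C, anti attack at C5) to the trans-4,5-diol methyl (3R,4S,5R)-3-acetoxy-4,5-dihydroxycyclohex-1-ene-1-carboxylate F6. The less hindered equatorial O5 hydroxyl, next to the C6 methylene, is then esterified selectively with 10 (DCC, cat. DMAP, CH2Cl2, −20 °C, Steglich esterification) to give 11.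

**Further compounds**

F1 | step 3 | methyl 3-hydroxy-2-nitrocyclohex-4-ene-1-carboxylate (racemic; nitro cis to hydroxyl, trans to ester) | O[C@@H]1[C@H]([N+](=O)[O-])[C@@H](C(=O)OC)CC=C1
F2 | step 3 | methyl 4,5-epoxy-3-hydroxy-2-nitrocyclohexane-1-carboxylate (racemic; epoxide cis to hydroxyl) | O[C@@H]1[C@H]([N+](=O)[O-])[C@@H](C(=O)OC)C[C@@H]2O[C@H]12
F3 | step 5 | methyl (3R,4S,5S)-4,5-epoxy-3-[(2S)-2-methoxy-2-phenylacetoxy]cyclohex-1-ene-1-carboxylate | CO[C@@H](c1ccccc1)C(=O)O[C@@H]1C=C(C(=O)OC)C[C@@H]2O[C@H]12
F4 | step 5 | methyl (3S,4R,5R)-4,5-epoxy-3-[(2S)-2-methoxy-2-phenylacetoxy]cyclohex-1-ene-1-carboxylate | CO[C@@H](c1ccccc1)C(=O)O[C@H]1C=C(C(=O)OC)C[C@H]2O[C@@H]12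
F5 | step 5 | methyl (3R,4R,5S)-4,5-epoxy-3-hydroxycyclohex-1-ene-1-carboxylate (single enantiomer) | O[C@@H]1C=C(C(=O)OC)C[C@@H]2O[C@H]12
F6 | step 6 | methyl (3R,4S,5R)-3-acetoxy-4,5-dihydroxycyclohex-1-ene-1-carboxylate | O[C@@H]1[C@H](OC(C)=O)C=C(C(=O)OC)C[C@H]1O
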